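**Retrosynthetic overview**

1. Ring C (the pyranone) is opened last at O1–C2 and C3–C(benzoyl): a 1,3-diketone from acetophenone 15 and methyl benzoate, the acetyl group coming from Friedel–Crafts acetylation of the symmetric aminoresorcinol 14.
2. The piperidine is cut at N–CH3 (reductive amination), at N–C6' (intramolecular displacement of a chloride) and at N–C2' (the key bond).
3. Feature used: in ring A the C7 oxygen sits ortho to C8, so the chain N–S–O7–C7–C8–C2' puts the nitrogen of an O7 sulfamate six atoms round from the benzylic C2'–H. A nitrene on that nitrogen inserts there, closes a temporary benzoxathiazine dioxide ring and sets C2' as R under catalyst control.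
4. The precursor, a 2-(5-chloropentyl)-5-methoxyresorcinol bearing one pivalate and one sulfamate, comes from 5-methoxyresorcinol by ortho-lithiation and alkylation of its bis-MOM ether.
5. Order of ring formation: oxathiazine (step 6, temporary), piperidine (step 7), oxathiazine removed (step 8), pyranone (step 12).

Key step: step 6

Assumption: the sense of induction of Rh2(nap)4 on an aryl O-sulfamate cannot be read off from its 3-arylpropyl sulfamate cases. The catalyst antipode that gives 4R is therefore fixed by one test run; the route is written for that antipode. Flavone numbering is used for the target; C2' is the piperidine carbon on C8 and C6' the piperidine CH2 on nitrogen.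

**Route**

Step 1
Reactants: 1 5-methoxyresorcinol
Product: 2 1-methoxy-3,5-bis(methoxymethoxy)benzene
Conditions: NaH (2.4 equiv), MOMCl (2.3 equiv), DMF, 0 °C → rt
Reagents that add atoms: chloromethyl methyl ether, COCCl
Why: Williamson-type O-alkylation of both sodium phenoxides with the hard electrophile MOMCl should give the bis-acetal, whose two OMOM groups direct the metalation of step 2.

Step 2
Reactants: 2 1-methoxy-3,5-bis(methoxymethoxy)benzene; 3 1-bromo-5-chloropentane
Product: 5 2-(5-chloropentyl)-5-methoxy-1,3-bis(methoxymethoxy)benzene, via C2-aryllithium 4 (not isolated)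
Conditions: n-BuLi (1.1 equiv), TMEDA, THF, 0 °C; then 3 (1.5 equiv), 0 °C → rt
Reagents that add atoms: none
Why: Directed ortho-metalation should occur at the carbon flanked by both OMOM groups (OMOM outranks OMe as a directing group), and SN2 alkylation of the aryllithium then takes the bromide of 3 and leaves the chloride for step 7.

Step 3
Reactants: 5 2-(5-chloropentyl)-5-methoxy-1,3-bis(methoxymethoxy)benzene
Product: 6 2-(5-chloropentyl)-5-methoxybenzene-1,3-diol
Conditions: HCl (1.25 M in MeOH), 40 °C
Reagents that add atoms: none
Why: Acid-catalysed acetal exchange to methanol should free both phenols while the aryl methyl ether and the primary chloride stay inert.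

Step 4
Reactants: 6 2-(5-chloropentyl)-5-methoxybenzene-1,3-diol
Product: 7 2-(5-chloropentyl)-3-hydroxy-5-methoxyphenyl pivalate
Conditions: PivCl (1.0 equiv, slow addition), Et3N, CH2Cl2, −40 → 0 °C
Reagents that add atoms: pivaloyl chloride, CC(C)(C)C(Cl)=O
Why: This is a statistical mono-esterification (acyl substitution at a phenoxide) of a diol whose two hydroxyls are equivalent, so no regiochemical question arises and unreacted 6 and the bis-pivalate (after methanolysis) can be returned to the step.

Step 5
Reactants: 7 2-(5-chloropentyl)-3-hydroxy-5-methoxyphenyl pivalate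
Product: 8 2-(5-chloropentyl)-5-methoxy-3-(sulfamoyloxy)phenyl pivalate
Conditions: ClSO2NCO, HCO2H, MeCN, 0 °C → rt (forms ClSO2NH2); then 7, DMA, 0 °C → rt
Reagents that add atoms: sulfamoyl chloride, NS(=O)(=O)Cl (made in the flask from chlorosulfonyl isocyanate, O=C=NS(=O)(=O)Cl, and formic acid)
Why: O-sulfamoylation of a phenol with sulfamoyl chloride in N,N-dimethylacetamide is the standard base-free preparation of aryl sulfamates and should leave the aryl pivalate and the alkyl chloride untouched.

Step 6
Reactants: 8 2-(5-chloropentyl)-5-methoxy-3-(sulfamoyloxy)phenyl pivalate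
Product: 10 (4R)-4-(4-chlorobutyl)-7-methoxy-2,2-dioxo-3,4-dihydro-1,2,3-benzoxathiazin-5-yl pivalate, via iminoiodinane 9 (not isolated)
Conditions: Rh2(nap)4 (2 mol %, one antipode), PhI=O (1.2 equiv), 3 Å MS, CH2Cl2, rt
Reagents that add atoms: none
Why: Iodosylbenzene should convert the sulfamate NH2 into the iminoiodinane 9, which passes its nitrogen to the dirhodium core (both rhodium atoms divalent) as a rhodium-bound nitrene, and this inserts into a C1–H bond of the pentyl chain in one concerted but asynchronous, hydride-transfer-like event. The closest known reaction type is the rhodium-catalysed intramolecular C–H amination of sulfamate esters, which is established for benzylic C–H bonds and has enantioselective variants with chiral dirhodium carboxamidates and carboxylates. The one ring that closes, the 3,4-dihydro-1,2,3-oxathiazine, does so by N–C4 bond formation through a six-membered N–S–O–C8a–C4a–C4 transition state in which the arene supplies two of the six atoms. The new stereocentre C4 (later C2' of the piperidine) is controlled by the catalyst, whose chiral carboxamidate pocket tells the two enantiotopic benzylic hydrogens apart, and the catalyst antipode that leads to 4R is the one used. The step needs site selectivity (benzylic CH2 against the four other CH2 groups and the arene) and chemoselectivity against ring oxidation; the substrate secures both because the short aryl–O tether reaches only C1 of the chain, the benzylic C–H bond is the most hydridic, and the pivalate and sulfamate esters keep the ring too electron-poor for arene amination, while iodosylbenzene is chosen so that no carboxylic acid is released onto the carboxamidate ligands.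

Step 7
Reactants: 10 (4R)-4-(4-chlorobutyl)-7-methoxy-2,2-dioxo-3,4-dihydro-1,2,3-benzoxathiazin-5-yl pivalate
Product: 11 (R)-piperidine-fused sulfamidate: compound 10 with N3 bonded to the terminal carbon of the C4 side chain in place of chlorine (a pyrido[1,2-c][1,2,3]benzoxathiazine S,S-dioxide with pivalate and methoxy unchanged)
Conditions: K2CO3, DMF, 60 °C
Reagents that add atoms: none
Why: The acidic sulfamidate N–H is deprotonated and the nitrogen should displace the primary chloride in a 6-exo-tet intramolecular N-alkylation that forms N–C6' and so the piperidine ring, without touching the stereocentre and with the hindered pivalate resisting acyl transfer.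

Step 8
Reactants: 11 (R)-piperidine-fused sulfamidate
Product: 12 5-methoxy-2-[(2R)-piperidin-2-yl]benzene-1,3-diol
Conditions: LiAlH4 (excess), THF, 0 → 50 °C; then aq. potassium sodium tartrate
Reagents that add atoms: none
Why: Hydride attack at the sulfonyl sulfur expels the phenoxide (reductive desulfonylation of an aryl sulfamidate, SO2 being lost on work-up) and the same reagent reduces the pivalate to the phenol, so the C2'–N bond is never broken and the configuration should be kept.

Step 9
Reactants: 12 5-methoxy-2-[(2R)-piperidin-2-yl]benzene-1,3-diol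
Product: 14 5-methoxy-2-[(2R)-1-methylpiperidin-2-yl]benzene-1,3-diol, via N-methyleneiminium ion 13 (not isolated)
Conditions: aq. HCHO (1.1 equiv), NaBH(OAc)3, AcOH, THF, 0 °C → rt
Reagents that add atoms: formaldehyde, C=O
Why: In this reductive amination the secondary amine condenses with formaldehyde and the iminium ion is reduced at once by the acyloxyborohydride, while near-stoichiometric formaldehyde at low temperature should keep the electron-rich ring from being hydroxymethylated.

Step 10
Reactants: 14 5-methoxy-2-[(2R)-1-methylpiperidin-2-yl]benzene-1,3-diol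
Product: 15 1-[2,4-dihydroxy-6-methoxy-3-((2R)-1-methylpiperidin-2-yl)phenyl]ethan-1-one
Conditions: BF3·OEt2 (excess, added first), Ac2O (1.2 equiv), CH2Cl2, 0 °C → rt; aq. NaHCO3 work-up
Reagents that add atoms: acetic anhydride, CC(=O)OC(C)=O
Why: Friedel–Crafts acetylation of a phloroglucinol-type ring should go cleanly because the two open ring positions are equivalent (each between OH and OMe), the first acyl group deactivates the ring against a second, and the amine is held as its BF3 adduct so that it is neither acylated nor turned into a leaving group.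

Step 11
Reactants: 15 1-[2,4-dihydroxy-6-methoxy-3-((2R)-1-methylpiperidin-2-yl)phenyl]ethan-1-one; 16 methyl benzoate
Product: 18 1-[2,4-dihydroxy-6-methoxy-3-((2R)-1-methylpiperidin-2-yl)phenyl]-3-phenylpropane-1,3-dione, via trisodium enolate 17 (not isolated)
Conditions: NaH (5 equiv), DMF, 0 °C → rt; then aq. HCl to pH 7–8
Reagents that add atoms: none
Why: Crossed Claisen condensation of the methyl-ketone enolate (formed beside the two phenoxides) with the non-enolisable ester should give the same 1,3-diketone as a Baker–Venkataraman rearrangement, driven by deprotonation of the product, and an ester is the benzoyl donor because it does not acylate the tertiary amine.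

Step 12
Reactants: 18 1-[2,4-dihydroxy-6-methoxy-3-((2R)-1-methylpiperidin-2-yl)phenyl]-3-phenylpropane-1,3-dione
Product: 19 (R)-7-hydroxy-5-methoxy-8-(1-methylpiperidin-2-yl)-2-phenyl-4H-chromen-4-one (target)
Conditions: conc. HCl, AcOH, 50 °C; then aq. NaHCO3
Reagents that add atoms: none
Why: Acid-catalysed cyclodehydration of the 2-hydroxyaryl 1,3-diketone (the closing step of the Baker–Venkataraman flavone synthesis) should form O1–C2 because only the hydroxyl ortho to the ketone can reach the benzoyl carbonyl, leaving the para hydroxyl as C7–OH, and the moderate temperature spares the benzylic C–N bond.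

**Compound list**

1 | 5-methoxyresorcinol (5-methoxybenzene-1,3-diol) | COc1cc(O)cc(O)c1 | starting material
2 | 1-methoxy-3,5-bis(methoxymethoxy)benzene | COCOc1cc(OC)cc(OCOC)c1 | intermediate
3 | 1-bromo-5-chloropentane | ClCCCCCBr | starting material
4 | [4-methoxy-2,6-bis(methoxymethoxy)phenyl]lithium (C2-aryllithium) | [Li]c1c(OCOC)cc(OC)cc1OCOC | intermediate
5 | 2-(5-chloropentyl)-5-methoxy-1,3-bis(methoxymethoxy)benzene | COCOc1cc(OC)cc(OCOC)c1CCCCCCl | intermediate
6 | 2-(5-chloropentyl)-5-methoxybenzene-1,3-diol | COc1cc(O)c(CCCCCCl)c(O)c1 | intermediate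
7 | 2-(5-chloropentyl)-3-hydroxy-5-methoxyphenyl pivalate | COc1cc(O)c(CCCCCCl)c(OC(=O)C(C)(C)C)c1 | intermediate
8 | 2-(5-chloropentyl)-5-methoxy-3-(sulfamoyloxy)phenyl pivalate | COc1cc(OS(N)(=O)=O)c(CCCCCCl)c(OC(=O)C(C)(C)C)c1 | intermediate
9 | 2-(5-chloropentyl)-5-methoxy-3-{[(phenyl-λ3-iodanylidene)sulfamoyl]oxy}phenyl pivalate (iminoiodinane) | COc1cc(OS(=O)(=O)N=Ic2ccccc2)c(CCCCCCl)c(OC(=O)C(C)(C)C)c1 | intermediate
10 | (4R)-4-(4-chlorobutyl)-7-methoxy-2,2-dioxo-3,4-dihydro-1,2,3-benzoxathiazin-5-yl pivalate | COc1cc2c(c(OC(=O)C(C)(C)C)c1)[C@@H](CCCCCl)NS(=O)(=O)O2 | intermediate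
11 | (R)-piperidine-fused sulfamidate (N3 of 10 joined to the chain terminus; pyrido[1,2-c][1,2,3]benzoxathiazine S,S-dioxide, pivalate and methoxy retained) | COc1cc2c(c(OC(=O)C(C)(C)C)c1)[C@H]1CCCCN1S(=O)(=O)O2 | intermediate
12 | 5-methoxy-2-[(2R)-piperidin-2-yl]benzene-1,3-diol | COc1cc(O)c([C@H]2CCCCN2)c(O)c1 | intermediate
13 | (2R)-2-(2,6-dihydroxy-4-methoxyphenyl)-1-methylidenepiperidin-1-ium | COc1cc(O)c([C@H]2CCCC[N+]2=C)c(O)c1 | intermediate
14 | 5-methoxy-2-[(2R)-1-methylpiperidin-2-yl]benzene-1,3-diol | COc1cc(O)c([C@H]2CCCCN2C)c(O)c1 | intermediate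
15 | 1-[2,4-dihydroxy-6-methoxy-3-((2R)-1-methylpiperidin-2-yl)phenyl]ethan-1-one | COc1cc(O)c([C@H]2CCCCN2C)c(O)c1C(C)=O | intermediate
16 | methyl benzoate | COC(=O)c1ccccc1 | starting material
17 | trisodium salt of 15 (bis-phenoxide methyl-ketone enolate) | [Na+].[Na+].[Na+].COc1cc([O-])c([C@H]2CCCCN2C)c([O-])c1C([O-])=C | intermediate
18 | 1-[2,4-dihydroxy-6-methoxy-3-((2R)-1-methylpiperidin-2-yl)phenyl]-3-phenylpropane-1,3-dione | COc1cc(O)c([C@H]2CCCCN2C)c(O)c1C(=O)CC(=O)c1ccccc1 | intermediate
19 | (R)-7-hydroxy-5-methoxy-8-(1-methylpiperidin-2-yl)-2-phenyl-4H-chromen-4-one | COc1cc(O)c([C@H]2CCCCN2C)c2oc(-c3ccccc3)cc(=O)c12 | target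

**Totals and risks**

Total step count: 12. Longest linear sequence: 12 steps (from 1).

Steps most likely to fail:

Step 6. The catalyst may discriminate poorly between the two enantiotopic benzylic hydrogens, because the tether runs through the arene and holds the chain differently from the aliphatic sulfamates on which such catalysts were developed. Insertion may also be slow enough for oxidative degradation of the sulfamate to compete. The fallback builds the same C4–N bond by reduction and sets out from compound 2. The aryllithium 4, generated as in step 2, is added to excess 5-chloropentanoyl chloride at −78 °C (inverse addition; the di-ortho-substituted ketone resists a second addition) to give 5-chloro-1-[4-methoxy-2,6-bis(methoxymethoxy)phenyl]pentan-1-one F1. HCl in MeOH removes both MOM groups to give 5-chloro-1-(2,6-dihydroxy-4-methoxyphenyl)pentan-1-one F2. Sulfamoyl chloride (1 equiv) in DMA should give 2-(5-chloropentanoyl)-3-hydroxy-5-methoxyphenyl sulfamate F3, which is expected to condense in the same flask onto the neighbouring ketone to give the cyclic N-sulfonyl ketimine 4-(4-chlorobutyl)-5-hydroxy-7-methoxy-1,2,3-benzoxathiazine 2,2-dioxide F4. Pivaloylation (PivCl, Et3N) gives 4-(4-chlorobutyl)-7-methoxy-2,2-dioxo-1,2,3-benzoxathiazin-5-yl pivalate F5. Asymmetric transfer hydrogenation of its C=N bond with RhCl(Cp*)[TsDPEN] (one antipode, chosen for 4R) and HCO2H/Et3N, a reduction well established for 4-substituted cyclic sulfamidate imines of this ring system, should give compound 10, where the route resumes at step 7.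

Step 10. Configuration may erode through reversible ionisation of the benzylic C–N bond under the Lewis acid (the ring is trioxygenated ortho and para to that carbon), and acylation may stop at oxygen. The fallback replaces electrophilic substitution by directed metalation and sets out from compound 14. Both phenols are protected (NaH, MOMCl, DMF) as (2R)-2-[4-methoxy-2,6-bis(methoxymethoxy)phenyl]-1-methylpiperidine F6. n-BuLi in THF at 0 °C should metalate the ring carbon between OMOM and OMe (the two such positions are equivalent) to give {3-methoxy-5-(methoxymethoxy)-... }aryllithium, i.e. [6-methoxy-2,4-bis(methoxymethoxy)-3-((2R)-1-methylpiperidin-2-yl)phenyl]lithium F7. Acylation with N-methoxy-N-methylacetamide gives 1-[6-methoxy-2,4-bis(methoxymethoxy)-3-((2R)-1-methylpiperidin-2-yl)phenyl]ethan-1-one F8. HCl in MeOH at rt removes the MOM groups and returns compound 15, where the route resumes at step 11.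

Step 9. Formaldehyde or the iminium ion may attack the very nucleophilic ring carbons (hydroxymethylation, Mannich-type oligomerisation) in competition with hydride capture. The fallback introduces the methyl carbon at the acyl oxidation level and sets out from compound 12. Heating in ethyl formate should formylate only the nitrogen, giving (2R)-2-(2,6-dihydroxy-4-methoxyphenyl)piperidine-1-carbaldehyde F9. LiAlH4 in THF at reflux reduces the formamide to the N-methyl group and returns compound 14, where the route resumes at step 10.

**Further compounds**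

F1 | step 6 | 5-chloro-1-[4-methoxy-2,6-bis(methoxymethoxy)phenyl]pentan-1-one | COCOc1cc(OC)cc(OCOC)c1C(=O)CCCCCl
F2 | step 6 | 5-chloro-1-(2,6-dihydroxy-4-methoxyphenyl)pentan-1-one | COc1cc(O)c(C(=O)CCCCCl)c(O)c1
F3 | step 6 | 2-(5-chloropentanoyl)-3-hydroxy-5-methoxyphenyl sulfamate | COc1cc(O)c(C(=O)CCCCCl)c(OS(N)(=O)=O)c1
F4 | step 6 | 4-(4-chlorobutyl)-5-hydroxy-7-methoxy-1,2,3-benzoxathiazine 2,2-dioxide | COc1cc(O)c2c(c1)OS(=O)(=O)N=C2CCCCCl
F5 | step 6 | 4-(4-chlorobutyl)-7-methoxy-2,2-dioxo-1,2,3-benzoxathiazin-5-yl pivalate | COc1cc(OC(=O)C(C)(C)C)c2c(c1)OS(=O)(=O)N=C2CCCCCl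
F6 | step 10 | (2R)-2-[4-methoxy-2,6-bis(methoxymethoxy)phenyl]-1-methylpiperidine | COCOc1cc(OC)cc(OCOC)c1[C@H]1CCCCN1C
F7 | step 10 | [6-methoxy-2,4-bis(methoxymethoxy)-3-((2R)-1-methylpiperidin-2-yl)phenyl]lithium | COCOc1c([Li])c(OC)cc(OCOC)c1[C@H]1CCCCN1C
F8 | step 10 | 1-[6-methoxy-2,4-bis(methoxymethoxy)-3-((2R)-1-methylpiperidin-2-yl)phenyl]ethan-1-one | COCOc1c(C(C)=O)c(OC)cc(OCOC)c1[C@H]1CCCCN1C
F9 | step 9 | (2R)-2-(2,6-dihydroxy-4-methoxyphenyl)piperidine-1-carbaldehyde | COc1cc(O)c([C@H]2CCCCN2C=O)c(O)c1
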